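The dihydropyran of the target (cyclopenta[c]pyran numbering) is an enol ether O2–C3=C4 with an acyl group on C3, cis-fused through C4a–C7a to the cyclopentane. This is the retron of an inverse-demand oxa-Diels–Alder reaction of a 2-acyl-1-oxadiene. The last step therefore joins two events in one flask. An acyclic (Z,Z)-dienyl boronate is acylated at C4 by 4-methyl-2-oxopentanoyl chloride (bond C3–C4), and the ene-dione so formed cyclises onto its (Z)-chromonyl alkene (bond C4a–C7a, and O2–C1). The precursor is built from (S)-citronellal, whose C7 methyl centre then controls C1, C4a and C7a.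

Key step: step 11

Remark: the labels C1, O2, C3, C4, C4a, C5, C6, C7 and C7a are those of the cyclopenta[c]pyran core of the target and denote the same atoms in every precursor. Lithium 2,2,6,6-tetramethylpiperidide and the phosphazene base are taken as purchased reagents.

Step 1
Reactants: 1 1-(2-hydroxy-6-methylphenyl)ethan-1-one
Product: 2 4-hydroxy-5-methyl-2H-chromen-2-one
Conditions: NaH, (EtO)2CO, toluene, 110 °C; then aq HCl
Reagents that add atoms: diethyl carbonate, CCOC(=O)OCC
Why: Claisen-type C-acylation of the methyl ketone enolate by diethyl carbonate, followed by lactonisation onto the phenoxide (the standard 4-hydroxycoumarin synthesis), should close the pyranone ring.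

Step 2
Reactants: 2 4-hydroxy-5-methyl-2H-chromen-2-one
Product: 3 2-methoxy-5-methyl-4H-chromen-4-one
Conditions: MeI, Ag2CO3, toluene, rt, dark
Reagents that add atoms: iodomethane, CI
Why: O-alkylation of the ambident 4-hydroxycoumarin anion as its silver salt should take place at the lactone carbonyl oxygen, because the 4-oxygen sits next to the peri 5-methyl group; any 4-methoxycoumarin isomer is removed by chromatography.

Step 3
Reactants: 3 2-methoxy-5-methyl-4H-chromen-4-one
Product: 4 3-iodo-2-methoxy-5-methyl-4H-chromen-4-one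
Conditions: N-iodosuccinimide, CF3CO2H (cat.), MeCN, rt
Reagents that add atoms: N-iodosuccinimide, O=C1CCC(=O)N1I
Why: electrophilic iodination, since C3 is the nucleophilic β-carbon of the cyclic ketene acetal and the only free position of the pyranone ring.

Step 4
Reactants: 5 (S)-citronellal
Product: 7 (3S)-3,7-dimethyloct-6-en-1-yne, via alkenyl nonaflate 6 (not isolated)
Conditions: C4F9SO2F, phosphazene base P2-Et, DMF, −20 °C → rt
Reagents that add atoms: none
Why: one-pot alkyne synthesis from an enolisable aldehyde, in which the enolate is O-sulfonylated to 6 and a second equivalent of base eliminates nonaflate (E2) to the terminal alkyne; the carbon count is unchanged and the C3 stereocentre is not involved.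

Step 5
Reactants: 4 3-iodo-2-methoxy-5-methyl-4H-chromen-4-one; 7 (3S)-3,7-dimethyloct-6-en-1-yne
Product: 8 3-[(3S)-3,7-dimethyloct-6-en-1-yn-1-yl]-2-methoxy-5-methyl-4H-chromen-4-one
Conditions: PdCl2(PPh3)2 (cat.), CuI (cat.), Et3N, THF, 40 °C
Reagents that add atoms: none
Why: Sonogashira coupling, in which the C–I bond of the 3-iodochromone adds readily to zerovalent palladium and the copper acetylide of 7 transmetalates; the remote trisubstituted alkene is inert.

Step 6
Reactants: 8 3-[(3S)-3,7-dimethyloct-6-en-1-yn-1-yl]-2-methoxy-5-methyl-4H-chromen-4-one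
Product: 10 (4S)-6-(2-methoxy-5-methyl-4-oxo-4H-chromen-3-yl)-4-methylhex-5-ynal, via diol 9 (not isolated)
Conditions: OsO4 (cat.), NaIO4, 2,6-lutidine, dioxane–H2O, rt
Reagents that add atoms: osmium tetroxide, O=[Os](=O)(=O)=O, the oxygen donor, regenerated by sodium periodate, [Na+].[O-]I(=O)(=O)=O
Why: Lemieux–Johnson oxidation, in which OsO4 dihydroxylates the electron-rich trisubstituted alkene far faster than the alkyne or the tetrasubstituted push–pull alkene of the chromone, and periodate cleaves diol 9 to the aldehyde and acetone.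

Step 7
Reactants: 11 bis[(pinacolato)boryl]methane
Product: 13 2,2'-(ethane-1,1-diyl)bis(4,4,5,5-tetramethyl-1,3,2-dioxaborolane), via lithiated bis(boronate) 12 (not isolated)
Conditions: lithium 2,2,6,6-tetramethylpiperidide, THF, 0 °C; then MeI, 0 °C → rt
Reagents that add atoms: iodomethane, CI
Why: deprotonation of the geminal bis(boronate) gives a carbanion stabilised by both empty boron p orbitals, and its alkylation with iodomethane is the standard route to substituted 1,1-diborylalkanes.

Step 8
Reactants: 10 (4S)-6-(2-methoxy-5-methyl-4-oxo-4H-chromen-3-yl)-4-methylhex-5-ynal; 13 2,2'-(ethane-1,1-diyl)bis(4,4,5,5-tetramethyl-1,3,2-dioxaborolane)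
Product: 15 2-methoxy-5-methyl-3-[(3S,6Z)-3-methyl-7-(4,4,5,5-tetramethyl-1,3,2-dioxaborolan-2-yl)oct-6-en-1-yn-1-yl]-4H-chromen-4-one, via lithiated diborylethane 14 (not isolated)
Conditions: lithium 2,2,6,6-tetramethylpiperidide, THF, 0 °C; then 10, −78 °C → rt
Reagents that add atoms: none
Why: boron–Wittig olefination, in which carbanion 14 adds to the aldehyde (far more electrophilic than the chromone carbonyl) and syn-elimination of the B–O pair through the less crowded oxaboretanide should leave the remaining boron trans to the chain, which is the (6Z) trisubstituted alkenyl boronate.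

Step 9
Reactants: 15 2-methoxy-5-methyl-3-[(3S,6Z)-3-methyl-7-(4,4,5,5-tetramethyl-1,3,2-dioxaborolan-2-yl)oct-6-en-1-yn-1-yl]-4H-chromen-4-one
Product: 16 2-methoxy-5-methyl-3-[(1Z,3S,6Z)-3-methyl-7-(4,4,5,5-tetramethyl-1,3,2-dioxaborolan-2-yl)octa-1,6-dien-1-yl]-4H-chromen-4-one
Conditions: H2 (1 atm), Pd/CaCO3 poisoned with Pb(OAc)2, quinoline, EtOAc, rt
Reagents that add atoms: none
Why: Lindlar semihydrogenation, in which syn delivery of hydrogen on the poisoned palladium surface converts the alkyne to the (1Z)-alkene, while the trisubstituted alkenyl boronate and the chromone double bond are not reduced.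

Step 10
Reactants: 17 4-methyl-2-oxopentanoic acid
Product: 18 4-methyl-2-oxopentanoyl chloride
Conditions: Cl2CHOMe, neat, 50 °C
Reagents that add atoms: dichloromethyl methyl ether, COC(Cl)Cl
Why: α,α-dichloromethyl methyl ether converts the α-keto acid into its acid chloride (the standard preparation of pyruvoyl-type chlorides) with loss of methyl formate and HCl.

Step 11
Reactants: 16 2-methoxy-5-methyl-3-[(1Z,3S,6Z)-3-methyl-7-(4,4,5,5-tetramethyl-1,3,2-dioxaborolan-2-yl)octa-1,6-dien-1-yl]-4H-chromen-4-one; 18 4-methyl-2-oxopentanoyl chloride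
Product: 20 2-methoxy-5-methyl-3-[(1S,4aS,7S,7aR)-4,7-dimethyl-3-(3-methylbutanoyl)-1,4a,5,6,7,7a-hexahydrocyclopenta[c]pyran-1-yl]-4H-chromen-4-one (target), via ene-dione 19 (not isolated)
Conditions: Pd(PPh3)4 (cat.), Cs2CO3, toluene, 45 °C; then 90 °C
Reagents that add atoms: none
Why: Acylative Suzuki–Miyaura coupling (oxidative addition of the C–Cl bond of 18 to zerovalent palladium, carbonate-assisted transmetalation of the alkenyl boronate with retention, reductive elimination) forms C3–C4 and gives the (E)-ene-dione 19, a 2-acyl-1-oxadiene; on warming, 19 undergoes an intramolecular inverse-electron-demand oxa-Diels–Alder reaction with the (Z)-alkene, which forms C4a–C7a and O2–C1 and turns the new C3–C4 bond into the enol ether double bond. The closest known reaction types are the ketone synthesis from acid chlorides and organoboron reagents and the intramolecular hetero-Diels–Alder reactions of β,γ-unsaturated α-dicarbonyl and alkylidene-1,3-dicarbonyl compounds that lead to iridoid-type cyclopenta[c]pyrans. The dihydropyran closes as the six-membered ring of the [4+2] cycloaddition, and the cyclopentane closes at the same time as its three-carbon tether through the bond C4a–C7a. C1 follows from suprafacial addition to the (Z)-alkene (chromone cis to C7, hence H1 cis to H7a); C7a follows from allylic 1,3-strain in the (Z)-alkene, which keeps H7 in the alkene plane and sends the tethered oxadiene to the face opposite the C7 methyl group; C4a follows from the short tether, which allows only the syn transition state and hence the cis ring fusion. The step needs acyl transfer without decarbonylation of the α-ketoacyl palladium intermediate, secured by the mild coupling temperature, and a polarity-matched cycloaddition, secured by the nucleophilic C7a of the 2-methoxychromonyl alkene and the electrophilic C4a of the ene-dione; the tether fixes the regiochemistry.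

Compound list
1 | 1-(2-hydroxy-6-methylphenyl)ethan-1-one | CC(=O)c1c(C)cccc1O | starting material
2 | 4-hydroxy-5-methyl-2H-chromen-2-one | Cc1cccc2oc(=O)cc(O)c12 | intermediate
3 | 2-methoxy-5-methyl-4H-chromen-4-one | COc1cc(=O)c2c(C)cccc2o1 | intermediate
4 | 3-iodo-2-methoxy-5-methyl-4H-chromen-4-one | COc1oc2cccc(C)c2c(=O)c1I | intermediate
5 | (S)-citronellal, (3S)-3,7-dimethyloct-6-enal | C[C@H](CC=O)CCC=C(C)C | starting material
6 | (3S)-3,7-dimethylocta-1,6-dien-1-yl nonafluorobutane-1-sulfonate (E/Z mixture) | C[C@H](C=COS(=O)(=O)C(F)(F)C(F)(F)C(F)(F)C(F)(F)F)CCC=C(C)C | intermediate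
7 | (3S)-3,7-dimethyloct-6-en-1-yne | C[C@H](C#C)CCC=C(C)C | intermediate
8 | 3-[(3S)-3,7-dimethyloct-6-en-1-yn-1-yl]-2-methoxy-5-methyl-4H-chromen-4-one | C[C@H](C#Cc1c(OC)oc2cccc(C)c2c1=O)CCC=C(C)C | intermediate
9 | 3-[(3S)-6,7-dihydroxy-3,7-dimethyloct-1-yn-1-yl]-2-methoxy-5-methyl-4H-chromen-4-one (both C6 epimers) | C[C@H](C#Cc1c(OC)oc2cccc(C)c2c1=O)CCC(O)C(C)(C)O | intermediate
10 | (4S)-6-(2-methoxy-5-methyl-4-oxo-4H-chromen-3-yl)-4-methylhex-5-ynal | C[C@H](C#Cc1c(OC)oc2cccc(C)c2c1=O)CCC=O | intermediate
11 | bis[(pinacolato)boryl]methane, 2,2'-methylenebis(4,4,5,5-tetramethyl-1,3,2-dioxaborolane) | CC1(C)OB(CB2OC(C)(C)C(C)(C)O2)OC1(C)C | starting material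
12 | [bis(4,4,5,5-tetramethyl-1,3,2-dioxaborolan-2-yl)methyl]lithium | [Li]C(B1OC(C)(C)C(C)(C)O1)B1OC(C)(C)C(C)(C)O1 | intermediate
13 | 2,2'-(ethane-1,1-diyl)bis(4,4,5,5-tetramethyl-1,3,2-dioxaborolane) | CC(B1OC(C)(C)C(C)(C)O1)B1OC(C)(C)C(C)(C)O1 | intermediate
14 | [1,1-bis(4,4,5,5-tetramethyl-1,3,2-dioxaborolan-2-yl)ethyl]lithium | [Li]C(C)(B1OC(C)(C)C(C)(C)O1)B1OC(C)(C)C(C)(C)O1 | intermediate
15 | 2-methoxy-5-methyl-3-[(3S,6Z)-3-methyl-7-(4,4,5,5-tetramethyl-1,3,2-dioxaborolan-2-yl)oct-6-en-1-yn-1-yl]-4H-chromen-4-one | C[C@H](C#Cc1c(OC)oc2cccc(C)c2c1=O)CC/C=C(\C)B1OC(C)(C)C(C)(C)O1 | intermediate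
16 | 2-methoxy-5-methyl-3-[(1Z,3S,6Z)-3-methyl-7-(4,4,5,5-tetramethyl-1,3,2-dioxaborolan-2-yl)octa-1,6-dien-1-yl]-4H-chromen-4-one | C[C@H](/C=C\c1c(OC)oc2cccc(C)c2c1=O)CC/C=C(\C)B1OC(C)(C)C(C)(C)O1 | intermediate
17 | 4-methyl-2-oxopentanoic acid | CC(C)CC(=O)C(=O)O | starting material
18 | 4-methyl-2-oxopentanoyl chloride | CC(C)CC(=O)C(=O)Cl | intermediate
19 | (6E,10S,11Z)-12-(2-methoxy-5-methyl-4-oxo-4H-chromen-3-yl)-2,6,10-trimethyldodeca-6,11-diene-4,5-dione | C[C@H](/C=C\c1c(OC)oc2cccc(C)c2c1=O)CC/C=C(\C)C(=O)C(=O)CC(C)C | intermediate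
20 | 2-methoxy-5-methyl-3-[(1S,4aS,7S,7aR)-4,7-dimethyl-3-(3-methylbutanoyl)-1,4a,5,6,7,7a-hexahydrocyclopenta[c]pyran-1-yl]-4H-chromen-4-one | COc1oc2cccc(C)c2c(=O)c1[C@H]1OC(C(=O)CC(C)C)=C(C)[C@H]2CC[C@H](C)[C@H]21 | target

Total step count: 11
Longest linear sequence: 8 steps (steps 1, 2, 3, 5, 6, 8, 9, 11)

Steps most likely to fail

Step 11 (key step). The acyl donor may be lost by decarbonylation of the α-ketoacyl palladium intermediate, or by base-induced hydrolysis before the pinacol boronate transmetalates. A stepwise, zwitterionic ring closure could also erode the transfer of the (Z)-alkene geometry to C1. The fallback sets out from 16 and 18 and moves the coupling to a base-free thioester manifold. Boronate 16 is hydrolysed with NaIO4 and NH4OAc in acetone–water to {(2Z,6S,7Z)-8-(2-methoxy-5-methyl-4-oxo-4H-chromen-3-yl)-6-methylocta-2,7-dien-2-yl}boronic acid F1. Acid chloride 18 is converted with thiophenol and pyridine in CH2Cl2 into S-phenyl 4-methyl-2-oxopentanethioate F2. A Liebeskind–Srogl coupling of F1 and F2 (Pd2(dba)3, tri(2-furyl)phosphine, copper thiophene-2-carboxylate C5H3CuO2S, THF, 50 °C), followed by warming in toluene, should then give the ene-dione and its cycloadduct in the same flask. The fallback comes back to the route at 19 and so at 20.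

Step 2. Alkylation of the ambident anion may occur at the 4-oxygen instead of the lactone oxygen. The fallback sets out from 1 and builds the 2-alkoxy chromone with fixed regiochemistry through sulfur. Ketone 1 with KOC(CH3)3 and CS2 in THF should give 4-hydroxy-5-methyl-2H-chromene-2-thione F3. S-Methylation (MeI, K2CO3, acetone) gives 5-methyl-2-(methylsulfanyl)-4H-chromen-4-one F4. Oxidation with mCPBA in CH2Cl2 gives 2-(methanesulfonyl)-5-methyl-4H-chromen-4-one F5. Addition–elimination with NaOCH3 in methanol at 0 °C replaces the sulfonyl group by methoxide. The fallback comes back to the route at 3.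

Step 4. Excess phosphazene base may cause propargyl–allenyl isomerisation of the terminal alkyne, which would also scramble the adjacent stereocentre. The fallback sets out from 5 and separates the two events. Tf2O with 2,6-di-tert-butyl-4-methylpyridine in CH2Cl2 at 0 °C gives the isolated enol triflate (3S)-3,7-dimethylocta-1,6-dien-1-yl trifluoromethanesulfonate F6. Lithium diisopropylamide (2.2 equiv) in THF at −78 °C then eliminates triflate and holds the product as its lithium acetylide, which cannot isomerise, until the quench. The fallback comes back to the route at 7.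

Further compounds
F1 | step 11 | {(2Z,6S,7Z)-8-(2-methoxy-5-methyl-4-oxo-4H-chromen-3-yl)-6-methylocta-2,7-dien-2-yl}boronic acid | C[C@H](/C=C\c1c(OC)oc2cccc(C)c2c1=O)CC/C=C(\C)B(O)O
F2 | step 11 | S-phenyl 4-methyl-2-oxopentanethioate | CC(C)CC(=O)C(=O)Sc1ccccc1
F3 | step 2 | 4-hydroxy-5-methyl-2H-chromene-2-thione | Cc1cccc2oc(=S)cc(O)c12
F4 | step 2 | 5-methyl-2-(methylsulfanyl)-4H-chromen-4-one | CSc1cc(=O)c2c(C)cccc2o1
F5 | step 2 | 2-(methanesulfonyl)-5-methyl-4H-chromen-4-one | CS(=O)(=O)c1cc(=O)c2c(C)cccc2o1
F6 | step 4 | (3S)-3,7-dimethylocta-1,6-dien-1-yl trifluoromethanesulfonate (E/Z mixture) | C[C@H](C=COS(=O)(=O)C(F)(F)F)CCC=C(C)C
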